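**Plan**
- Cuts (isochromene numbering): O2–C1 and C4a–C8a together, which opens both rings to one chain; then C8–C8a, the O7 ester, C6–C7 and C3–C4.
- Enabling feature: the pyran ring (C1, O2, C3, C4, C4a, C8a) is a 4-alkylidene-4H-pyran. C4a is β to the C3 and C6 carbonyls and C8a/C1 are α/β to the C8 carbonyl, so an enone unit O2=C3–C4=C4a and a C8a=C1 enaminone can unite. The C4a–C8a bond is shared with the carbocycle (C4a–C5–C6–C7–C8–C8a).
- Forward: the chain is joined at C6–C7 (aldol), then C8–C8a (alkynyl Grignard). NMe2 is put on C1 as a removable activating group, the chain is oxidized to the triketone, and one acid-promoted step closes carbocycle and pyran and expels the amine.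
- Stereochemistry: C7 (R), the only stereocentre, comes from (S)-lactic acid by self-regeneration of stereocentres through the pivalaldehyde dioxolanone and is quaternary from step 5 on.

Key step: step 12

Assumption: the silyloxy- or hydroxy-bearing carbons of 6–11, 13 and 15–17 (future C3 and C6) are carried as epimer mixtures because both become ketones in step 11; their SMILES show configuration only at the dioxolanone carbons and the quaternary carbon.

**Step 1**
Reactants: 1 (S)-lactic acid; 2 pivalaldehyde
Product: 3 (2S,5S)-2-tert-butyl-5-methyl-1,3-dioxolan-4-one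
Conditions: cat. TsOH, cat. H2SO4, pentane, reflux (Dean–Stark); crystallization from pentane/Et2O at −78 °C
Reagents that add atoms: none
Why: Acid-catalysed acetalization should give mainly the cis dioxolanone, which crystallizes pure, while the lactic acid centre is not touched.

**Step 2**
Reactants: 4 octanal; 5 propargyl bromide
Product: 6 undec-1-yn-4-ol (racemic)
Conditions: Zn dust, THF, 0 °C to rt; aq. NH4Cl
Reagents that add atoms: none
Why: Barbier propargylation with zinc should give the homopropargylic alcohol through SE2′ addition of the organozinc to the aldehyde, and the new centre is irrelevant because it later becomes a ketone.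

**Step 3**
Reactants: 6 undec-1-yn-4-ol
Product: 7 tert-butyl(dimethyl)(undec-1-yn-4-yloxy)silane
Conditions: TBSCl, imidazole, DMF, rt
Reagents that add atoms: tert-butyldimethylsilyl chloride, CC(C)(C)[Si](C)(C)Cl
Why: Standard silylation of an unhindered secondary alcohol should give an ether that tolerates the organolithium, enolate and Grignard steps.

**Step 4**
Reactants: 7 tert-butyl(dimethyl)(undec-1-yn-4-yloxy)silane
Product: 8 5-[(tert-butyldimethylsilyl)oxy]dodec-2-ynal
Conditions: n-BuLi, THF, −78 °C; DMF, −78 to 0 °C; inverse quench into aq. KH2PO4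
Reagents that add atoms: N,N-dimethylformamide, CN(C)C=O
Why: Lithiation of the terminal alkyne and formylation with DMF should give the ynal, and the buffered inverse quench should keep the liberated amine from adding to it.

**Step 5**
Reactants: 3 (2S,5S)-2-tert-butyl-5-methyl-1,3-dioxolan-4-one; 8 5-[(tert-butyldimethylsilyl)oxy]dodec-2-ynal
Product: 9 (2S,5R)-2-tert-butyl-5-{5-[(tert-butyldimethylsilyl)oxy]-1-hydroxydodec-2-yn-1-yl}-5-methyl-1,3-dioxolan-4-one
Conditions: LDA, THF, −78 °C; then 8, −78 °C; aq. NH4Cl
Reagents that add atoms: none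
Why: In this aldol reaction by self-regeneration of stereocentres the aldehyde should attack the planar lithium enolate anti to the tert-butyl group, so the new C–C bond takes the place of the former hydrogen (retention) and fixes the quaternary centre, while the carbinol configuration is neither controlled nor needed.

**Step 6**
Reactants: 9 the aldol adduct
Product: 10 (2S,5R)-5-{1,5-bis[(tert-butyldimethylsilyl)oxy]dodec-2-yn-1-yl}-2-tert-butyl-5-methyl-1,3-dioxolan-4-one
Conditions: TBSOTf, 2,6-lutidine, CH2Cl2, −78 to 0 °C
Reagents that add atoms: tert-butyldimethylsilyl trifluoromethanesulfonate, CC(C)(C)[Si](C)(C)OS(=O)(=O)C(F)(F)F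
Why: Silyl triflate protection of the hindered secondary alcohol should block retro-aldol cleavage and keep this oxygen out of the later acylation.

**Step 7**
Reactants: 10 the bis-silyl dioxolanone
Product: 11 (2R)-3,7-bis[(tert-butyldimethylsilyl)oxy]-2-hydroxy-N-methoxy-N,2-dimethyltetradec-4-ynamide
Conditions: MeNH(OMe)·HCl, i-PrMgCl, THF, −20 to 0 °C; aq. NH4Cl
Reagents that add atoms: N,O-dimethylhydroxylamine hydrochloride, CNOC.Cl
Why: Aminolysis of the activated acetal-lactone by the magnesium amide (Weinreb amide formation from a lactone) should open the ring, and the hemiacetal left behind should lose pivalaldehyde to free the tertiary alcohol without touching the quaternary centre.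

**Step 8**
Reactants: 11 the hydroxy Weinreb amide; 12 decanoyl chloride
Product: 13 (2R)-3,7-bis[(tert-butyldimethylsilyl)oxy]-1-[methoxy(methyl)amino]-2-methyl-1-oxotetradec-4-yn-2-yl decanoate
Conditions: Et3N, DMAP, CH2Cl2, 0 to 40 °C
Reagents that add atoms: none
Why: DMAP-catalysed acyl transfer should esterify the only free hydroxyl, so the tertiary oxygen is capped before any ynone or enaminone exists that it could attack.

**Step 9**
Reactants: 13 the decanoate Weinreb amide; 14 ethynylmagnesium bromide
Product: 16 (1E,4R)-5,9-bis[(tert-butyldimethylsilyl)oxy]-1-(dimethylamino)-4-methyl-3-oxohexadec-1-en-6-yn-4-yl decanoate, via terminal ynone 15 (not isolated)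
Conditions: 14, THF, 0 °C to rt; cold aq. citric acid; then Me2NH (2 M in THF), 0 °C
Reagents that add atoms: dimethylamine, CNC
Why: In this Weinreb ketone synthesis the chelated tetrahedral adduct should prevent over-addition and the amide should react ahead of the hindered tertiary ester, after which aza-Michael addition of dimethylamine to the terminal ynone should give the E-enaminone.

**Step 10**
Reactants: 16 the bis-silyl enaminone
Product: 17 (1E,4R)-1-(dimethylamino)-5,9-dihydroxy-4-methyl-3-oxohexadec-1-en-6-yn-4-yl decanoate
Conditions: HF·pyridine, pyridine, THF, 0 °C to rt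
Reagents that add atoms: none
Why: Fluoride cleavage of both silyl ethers under weakly acidic conditions should leave the enaminone intact and should suppress 1,2-acyl migration from the tertiary to the neighbouring secondary oxygen.

**Step 11**
Reactants: 17 the diol
Product: 18 (1E,4S)-1-(dimethylamino)-4-methyl-3,5,9-trioxohexadec-1-en-6-yn-4-yl decanoate
Conditions: Dess–Martin periodinane, NaHCO3, CH2Cl2, 0 °C; aq. Na2S2O3/NaHCO3; crude used at once
Reagents that add atoms: none
Why: Dess–Martin oxidation should convert the propargylic and the homopropargylic alcohol to the ynone and the ketone under buffered conditions, and any early ring closure would only anticipate step 12.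

**Step 12**
Reactants: 18 the triketo enaminone
Product: 20 (7R)-3-heptyl-7-methyl-6,8-dioxo-7,8-dihydro-6H-isochromen-7-yl decanoate, via aminomethylidene cyclohexenedione 19 (not isolated)
Conditions: AcOH, toluene (1:5), rt to 50 °C
Reagents that add atoms: none
Why: Proposed new method: in acetic acid the enaminone α-carbon of 18 (future C8a, the only carbon nucleophile) should add in Michael fashion to the alkyne carbon that is β to the C6 ketone and, through the allene tautomer of the 2-yne-1,5-dione, also β to the C3 ketone (future C4a), which gives 19; the dienol oxygen of the C3 ketone should then add to the protonated aminomethylidene carbon (future C1) and dimethylamine should leave as its acetate, so the sum is an inverse-demand oxa-[4+2] union of O2=C3–C4=C4a with C8a=C1 followed by β-elimination. The closest known reaction types are the Bohlmann–Rahtz enamine–ynone Michael addition for the C–C bond and, for the C–O bond, the closure of enaminones by an internal oxygen with loss of the amine (o-hydroxyaryl enaminones to chromones, α′-hydroxy ynones with a secondary amine to 3(2H)-furanones); running both on one chain to close two rings has no direct precedent. The carbocycle closes 6-endo-dig on the ynone (the same carbon is attacked if the allene reacts), and the pyran closes 6-exo-trig on the iminium carbon before elimination restores C8a=C1. No stereocentre is formed, and C7 is quaternary with no enolizable neighbour, so it cannot epimerize. The step needs carbon rather than oxygen attack of the ambident enaminone and closure at C4a rather than C5: the soft acceptor and the reversibility of an oxa-Michael adduct favour carbon, attack at C5 would be an anti-Michael five-ring closure, the tertiary nitrogen rules out the pyridine closure of the Bohlmann–Rahtz reaction, and the acid holds the liberated amine as its salt so that it cannot open the pyran.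

**Compound list**
1 | (S)-lactic acid | C[C@H](O)C(=O)O | starting material
2 | pivalaldehyde | CC(C)(C)C=O | starting material
3 | (2S,5S)-2-tert-butyl-5-methyl-1,3-dioxolan-4-one | C[C@@H]1O[C@H](C(C)(C)C)OC1=O | intermediate
4 | octanal | CCCCCCCC=O | starting material
5 | propargyl bromide | C#CCBr | starting material
6 | undec-1-yn-4-ol (racemic) | C#CCC(O)CCCCCCC | intermediate
7 | tert-butyl(dimethyl)(undec-1-yn-4-yloxy)silane | C#CCC(O[Si](C)(C)C(C)(C)C)CCCCCCC | intermediate
8 | 5-[(tert-butyldimethylsilyl)oxy]dodec-2-ynal | O=CC#CCC(O[Si](C)(C)C(C)(C)C)CCCCCCC | intermediate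
9 | (2S,5R)-2-tert-butyl-5-{5-[(tert-butyldimethylsilyl)oxy]-1-hydroxydodec-2-yn-1-yl}-5-methyl-1,3-dioxolan-4-one | C[C@]1(C(O)C#CCC(O[Si](C)(C)C(C)(C)C)CCCCCCC)O[C@H](C(C)(C)C)OC1=O | intermediate
10 | (2S,5R)-5-{1,5-bis[(tert-butyldimethylsilyl)oxy]dodec-2-yn-1-yl}-2-tert-butyl-5-methyl-1,3-dioxolan-4-one | C[C@]1(C(O[Si](C)(C)C(C)(C)C)C#CCC(O[Si](C)(C)C(C)(C)C)CCCCCCC)O[C@H](C(C)(C)C)OC1=O | intermediate
11 | (2R)-3,7-bis[(tert-butyldimethylsilyl)oxy]-2-hydroxy-N-methoxy-N,2-dimethyltetradec-4-ynamide | O[C@@](C)(C(=O)N(C)OC)C(O[Si](C)(C)C(C)(C)C)C#CCC(O[Si](C)(C)C(C)(C)C)CCCCCCC | intermediate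
12 | decanoyl chloride | CCCCCCCCCC(=O)Cl | starting material
13 | (2R)-3,7-bis[(tert-butyldimethylsilyl)oxy]-1-[methoxy(methyl)amino]-2-methyl-1-oxotetradec-4-yn-2-yl decanoate | CCCCCCCCCC(=O)O[C@@](C)(C(=O)N(C)OC)C(O[Si](C)(C)C(C)(C)C)C#CCC(O[Si](C)(C)C(C)(C)C)CCCCCCC | intermediate
14 | ethynylmagnesium bromide | C#C[Mg]Br | starting material
15 | (4R)-5,9-bis[(tert-butyldimethylsilyl)oxy]-4-methyl-3-oxohexadeca-1,6-diyn-4-yl decanoate | CCCCCCCCCC(=O)O[C@@](C)(C(=O)C#C)C(O[Si](C)(C)C(C)(C)C)C#CCC(O[Si](C)(C)C(C)(C)C)CCCCCCC | intermediate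
16 | (1E,4R)-5,9-bis[(tert-butyldimethylsilyl)oxy]-1-(dimethylamino)-4-methyl-3-oxohexadec-1-en-6-yn-4-yl decanoate | CCCCCCCCCC(=O)O[C@@](C)(C(=O)/C=C/N(C)C)C(O[Si](C)(C)C(C)(C)C)C#CCC(O[Si](C)(C)C(C)(C)C)CCCCCCC | intermediate
17 | (1E,4R)-1-(dimethylamino)-5,9-dihydroxy-4-methyl-3-oxohexadec-1-en-6-yn-4-yl decanoate | CCCCCCCCCC(=O)O[C@@](C)(C(=O)/C=C/N(C)C)C(O)C#CCC(O)CCCCCCC | intermediate
18 | (1E,4S)-1-(dimethylamino)-4-methyl-3,5,9-trioxohexadec-1-en-6-yn-4-yl decanoate | CCCCCCCCCC(=O)O[C@@](C)(C(=O)/C=C/N(C)C)C(=O)C#CCC(=O)CCCCCCC | intermediate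
19 | (1R)-3-[(dimethylamino)methylidene]-1-methyl-2,6-dioxo-4-(2-oxononyl)cyclohex-4-en-1-yl decanoate (exocyclic C=C geometry not defined) | CCCCCCCCCC(=O)O[C@]1(C)C(=O)C=C(CC(=O)CCCCCCC)C(=CN(C)C)C1=O | intermediate
20 | (7R)-3-heptyl-7-methyl-6,8-dioxo-7,8-dihydro-6H-isochromen-7-yl decanoate | CCCCCCCCCC(=O)O[C@]1(C)C(=O)C=C2C=C(CCCCCCC)OC=C2C1=O | target

**Step count and risks**
Total steps: 12. Longest linear sequence: 11 steps (from octanal 4, steps 2–12); 9 steps from lactic acid 1.

Steps most likely to fail:

1. Step 12 (Proposed new method). The enaminone may attack the ynone through oxygen instead of carbon, the yne-dione may isomerize to an allenyl ketone that closes to a furan, or the sequence may stall before the amine leaves. The fallback runs the two bond formations as separate steps of known type with water instead of the amine as leaving group. From 18, mild hydrolysis of the enaminone (AcOH, NaOAc, aq. THF) should give the hydroxymethylene ketone (4S)-4-methyl-1,3,5,9-tetraoxohexadec-6-yn-4-yl decanoate F1. Intramolecular Michael addition of this 1,3-dicarbonyl unit to the ynone (cat. Yb(OTf)3 or cat. Et3N, CH2Cl2) should give the carbocycle (1R)-3-(hydroxymethylidene)-1-methyl-2,6-dioxo-4-(2-oxononyl)cyclohex-4-en-1-yl decanoate F2. Acid cyclodehydration of its 1,5-dicarbonyl unit (TsOH, toluene, 4 Å sieves) should close the pyran and return to the route at 20.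

2. Step 11. The periodinane may attack the electron-rich enaminone carbon or over-oxidize the activated methylene of 18. The fallback changes the order so that no enaminone is present during the oxidation. From 15, isolated after the Grignard stage of step 9, HF·pyridine should give the diol (4R)-5,9-dihydroxy-4-methyl-3-oxohexadeca-1,6-diyn-4-yl decanoate F3. Dess–Martin oxidation, to which a terminal ynone is inert, should give the bis-ynone (4S)-4-methyl-3,5,9-trioxohexadeca-1,6-diyn-4-yl decanoate F4. One equivalent of Me2NH in THF at −78 °C should add to the more reactive terminal ynone and return to the route at 18.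

3. Step 9. The Grignard reagent may attack the decanoate, or may fail to add to the hindered amide. The fallback replaces the amide by an aldehyde as the electrophile. From 13, the Schwartz reagent (Cp2Zr(H)Cl, THF, rt) should reduce the Weinreb amide in the presence of the ester to the aldehyde (2R)-3,7-bis[(tert-butyldimethylsilyl)oxy]-2-methyl-1-oxotetradec-4-yn-2-yl decanoate F5. Reagent 14 at −78 °C, quenched cold with AcOH to prevent acyl migration, should give the propargylic alcohol (4S)-5,9-bis[(tert-butyldimethylsilyl)oxy]-3-hydroxy-4-methylhexadeca-1,6-diyn-4-yl decanoate F6. Dess–Martin oxidation should return to the route at 15, which takes up Me2NH as in step 9 to give 16.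

**Further compounds**
F1 | step 12 | (4S)-4-methyl-1,3,5,9-tetraoxohexadec-6-yn-4-yl decanoate | CCCCCCCCCC(=O)O[C@@](C)(C(=O)CC=O)C(=O)C#CCC(=O)CCCCCCC
F2 | step 12 | (1R)-3-(hydroxymethylidene)-1-methyl-2,6-dioxo-4-(2-oxononyl)cyclohex-4-en-1-yl decanoate | CCCCCCCCCC(=O)O[C@]1(C)C(=O)C=C(CC(=O)CCCCCCC)C(=CO)C1=O
F3 | step 11 | (4R)-5,9-dihydroxy-4-methyl-3-oxohexadeca-1,6-diyn-4-yl decanoate | CCCCCCCCCC(=O)O[C@@](C)(C(=O)C#C)C(O)C#CCC(O)CCCCCCC
F4 | step 11 | (4S)-4-methyl-3,5,9-trioxohexadeca-1,6-diyn-4-yl decanoate | CCCCCCCCCC(=O)O[C@@](C)(C(=O)C#C)C(=O)C#CCC(=O)CCCCCCC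
F5 | step 9 | (2R)-3,7-bis[(tert-butyldimethylsilyl)oxy]-2-methyl-1-oxotetradec-4-yn-2-yl decanoate | CCCCCCCCCC(=O)O[C@@](C)(C=O)C(O[Si](C)(C)C(C)(C)C)C#CCC(O[Si](C)(C)C(C)(C)C)CCCCCCC
F6 | step 9 | (4S)-5,9-bis[(tert-butyldimethylsilyl)oxy]-3-hydroxy-4-methylhexadeca-1,6-diyn-4-yl decanoate | CCCCCCCCCC(=O)O[C@@](C)(C(O)C#C)C(O[Si](C)(C)C(C)(C)C)C#CCC(O[Si](C)(C)C(C)(C)C)CCCCCCC
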